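## Retrosynthetic overview

1. The all-E triene is cut at C2'–C3' (Stille): core vinyl iodide 21 plus stannyl dienamide 27, the latter from (E)-3-iodoacrylic acid, the bought aminocyclopentenone and a distannylethene.
2. The secondary hydroxyl (C5; ring numbering C1 = ketone, C2 = N-bearing carbon, C4 = tertiary carbinol) comes from a boronate-tethered syn-hydration of the 2-amido-quinol 19. The enamide C2–N bond comes from a CuI-catalysed coupling of iodoenone 10 with amide 15.
3. The six-membered ring, the only ring made, is formed by a Diels–Alder reaction of Danishefsky's diene with the methylene-dioxolanone 5 from (S)-lactic acid. The lactate carbons become C1', C4 and C5, and the lactate oxygen becomes the tertiary OH.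
4. The acyl side chain comes from (S)-3-bromo-2-methylpropan-1-ol (Cu-catalysed propylation, oxidation/Wittig, aminolysis).
5. Ring order: cyclohexene (step 3); the cyclopentenone ring is bought.

Assumption: (S)-3-bromo-2-methylpropan-1-ol, (E)-3-iodoacrylic acid, (E)-1,2-bis(tributylstannyl)ethene, Danishefsky's diene and 2-amino-3-hydroxycyclopent-2-en-1-one hydrochloride are taken as catalogue chemicals.

## Route

Step 1
Reactants: 1 (S)-lactic acid; 2 pivalaldehyde
Product: 3 (2S,5S)-2-tert-butyl-5-methyl-1,3-dioxolan-4-one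
Conditions: TsOH·H2O (cat.), H2SO4 (cat.), pentane, reflux, Dean–Stark; recrystallise at −78 °C
Reagents that add atoms: none
Why: Acid-catalysed acetalisation (Seebach dioxolanone) in which the lactate stereocentre directs the new acetal carbon to the cis isomer, so the chirality is stored at C2 before C5 is flattened.

Step 2
Reactants: 3 (2S,5S)-2-tert-butyl-5-methyl-1,3-dioxolan-4-one
Product: 5 (S)-2-tert-butyl-5-methylidene-1,3-dioxolan-4-one, via bromide 4 (not isolated)
Conditions: NBS, AIBN (cat.), CCl4, reflux; then Et3N, 0 °C → rt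
Reagents that add atoms: none
Why: Wohl–Ziegler radical bromination at the captodative C5 followed by E2 dehydrobromination gives the exocyclic alkene, and the acetal stereocentre is untouched.

Step 3
Reactants: 5 (S)-2-tert-butyl-5-methylidene-1,3-dioxolan-4-one; 6 (E)-1-methoxy-3-(trimethylsilyloxy)buta-1,3-diene (Danishefsky's diene)
Product: 7 (2S,5R,6S)-2-tert-butyl-6-methoxy-8-(trimethylsilyloxy)-1,3-dioxaspiro[4.5]dec-7-en-4-one (major isomer; its C6 epimer converges in step 4)
Conditions: toluene, BHT (trace), 90 °C, sealed tube, 36 h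
Reagents that add atoms: none
Why: Thermal Diels–Alder cycloaddition builds the carbocycle; the CH2 terminus of the diene bonds to the exocyclic CH2 of the captodative dienophile and the diene adds to the face anti to tert-butyl, which sets the quaternary carbinol carbon (future C4).

Step 4
Reactants: 7 (2S,5R,6S)-2-tert-butyl-6-methoxy-8-(trimethylsilyloxy)-1,3-dioxaspiro[4.5]dec-7-en-4-one
Product: 9 (R)-4-hydroxy-4-(hydroxymethyl)cyclohex-2-en-1-one, via diol silyl enol ether 8 (not isolated)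
Conditions: LiAlH4, THF, 0 °C; then 1 M HCl, THF, 0 °C → rt
Reagents that add atoms: none
Why: Hydride reduction opens the acylal lactone to the 1,2-diol (released pivalaldehyde is reduced), then acid hydrolysis of the silyl enol ether and beta-elimination of methanol give the enone without touching the quaternary centre.

Step 5
Reactants: 9 (R)-4-hydroxy-4-(hydroxymethyl)cyclohex-2-en-1-one
Product: 10 (R)-4-hydroxy-4-(hydroxymethyl)-2-iodocyclohex-2-en-1-one
Conditions: I2, pyridine–CH2Cl2 (1:1), 0 °C → rt, dark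
Reagents that add atoms: iodine, II
Why: Johnson alpha-iodination of an enone (pyridine conjugate addition, iodination of the enolate, elimination) places iodine only at C2.

Step 6
Reactants: 11 (S)-3-bromo-2-methylpropan-1-ol
Product: 12 (R)-2-methylhexan-1-ol
Conditions: n-PrMgBr (3 equiv), Li2CuCl4 (5 mol%), THF, −78 °C → rt; NH4Cl (aq)
Reagents that add atoms: n-propylmagnesium bromide, CCC[Mg]Br
Why: Kochi-type copper-catalysed sp3–sp3 coupling of the primary bromide (the first equivalent of Grignard reagent makes the alkoxide); the stereocentre is not at the reacting carbon, so only its descriptor changes.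

Step 7
Reactants: 12 (R)-2-methylhexan-1-ol
Product: 14 ethyl (2E,4R)-2,4-dimethyloct-2-enoate, via (R)-2-methylhexanal 13 (not isolated)
Conditions: Dess–Martin periodinane, Ph3P=C(Me)CO2Et, CH2Cl2, rt
Reagents that add atoms: ethyl 2-(triphenylphosphoranylidene)propanoate, CCOC(=O)C(C)=P(c1ccccc1)(c1ccccc1)c1ccccc1
Why: Dess–Martin oxidation with in situ Wittig trapping by the stabilised ylide gives the E-trisubstituted enoate under non-basic conditions, so the alpha-stereocentre of the aldehyde is not epimerised.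

Step 8
Reactants: 14 ethyl (2E,4R)-2,4-dimethyloct-2-enoate
Product: 15 (2E,4R)-2,4-dimethyloct-2-enamide
Conditions: AlMe3, NH4Cl, toluene, 50 °C; then 1 M HCl
Reagents that add atoms: ammonium chloride, [NH4+].[Cl-]
Why: Weinreb-type aminolysis by the aluminium amide made in situ converts the hindered enoate directly into the primary amide without conjugate addition.

Step 9
Reactants: 10 (R)-4-hydroxy-4-(hydroxymethyl)-2-iodocyclohex-2-en-1-one; 15 (2E,4R)-2,4-dimethyloct-2-enamide
Product: 16 (2E,4R)-N-[(3R)-3-hydroxy-3-(hydroxymethyl)-6-oxocyclohex-1-en-1-yl]-2,4-dimethyloct-2-enamide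
Conditions: CuI (10 mol%), N,N'-dimethylethylenediamine (20 mol%), K2CO3, toluene, 60 °C
Reagents that add atoms: none
Why: Goldberg/Buchwald-type copper-catalysed vinylic C–N coupling of the activated alpha-iodoenone with the primary amide is N-selective over the free hydroxyls and gives the 2-amido-enone.

Step 10
Reactants: 16 (2E,4R)-N-[(3R)-3-hydroxy-3-(hydroxymethyl)-6-oxocyclohex-1-en-1-yl]-2,4-dimethyloct-2-enamide
Product: 17 (2E,4R)-N-[(3R)-3-formyl-3-hydroxy-6-oxocyclohex-1-en-1-yl]-2,4-dimethyloct-2-enamide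
Conditions: IBX, DMSO, rt
Reagents that add atoms: none
Why: IBX oxidises the primary alcohol to the aldehyde without cleaving the 1,2-diol, and the tertiary alcohol cannot be oxidised.

Step 11
Reactants: 17 (2E,4R)-N-[(3R)-3-formyl-3-hydroxy-6-oxocyclohex-1-en-1-yl]-2,4-dimethyloct-2-enamide
Product: 18 (2E,4R)-N-[(3R)-3-hydroxy-3-[(E)-2-iodoethenyl]-6-oxocyclohex-1-en-1-yl]-2,4-dimethyloct-2-enamide
Conditions: CrCl2 (8 equiv), CHI3 (3 equiv), THF–dioxane, 0 °C → rt
Reagents that add atoms: iodoform, IC(I)I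
Why: Takai olefination is aldehyde-selective in the presence of the enone and gives the E-vinyl iodide from the hindered aldehyde; it is run before the dienone exists because divalent chromium could reductively aromatise a quinol.

Step 12
Reactants: 18 (2E,4R)-N-[(3R)-3-hydroxy-3-[(E)-2-iodoethenyl]-6-oxocyclohex-1-en-1-yl]-2,4-dimethyloct-2-enamide
Product: 19 (2E,4R)-N-[(3R)-3-hydroxy-3-[(E)-2-iodoethenyl]-6-oxocyclohexa-1,4-dien-1-yl]-2,4-dimethyloct-2-enamide
Conditions: IBX, 4-methoxypyridine N-oxide, DMSO, rt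
Reagents that add atoms: none
Why: IBX-mediated dehydrogenation (Nicolaou) at the only enolisable position gives the cross-conjugated dienone, and C4 stays stereogenic because the amide makes the two ring arms different.

Step 13
Reactants: 19 (2E,4R)-N-[(3R)-3-hydroxy-3-[(E)-2-iodoethenyl]-6-oxocyclohexa-1,4-dien-1-yl]-2,4-dimethyloct-2-enamide
Product: 21 (2E,4R)-N-[(3R,4R)-3,4-dihydroxy-3-[(E)-2-iodoethenyl]-6-oxocyclohex-1-en-1-yl]-2,4-dimethyloct-2-enamide, via phenylboronate 20 (not isolated)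
Conditions: PhB(OH)2, i-Pr2NH (20 mol%), 4 Å MS, CH2Cl2, rt; then 30% H2O2, pH 7 buffer, THF, 0 °C
Reagents that add atoms: phenylboronic acid, OB(O)c1ccccc1
Why: Boronic-acid-tethered oxa-Michael addition: the hemiester on the tertiary OH delivers its B–OH oxygen intramolecularly to the more electrophilic, unsubstituted enone carbon on the same face, so the new carbinol is set cis to the tertiary OH, and oxidative work-up frees the diol.

Step 14
Reactants: 22 (E)-3-iodoprop-2-enoic acid; 23 2-amino-3-hydroxycyclopent-2-en-1-one hydrochloride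
Product: 25 (E)-N-(2-hydroxy-5-oxocyclopent-1-en-1-yl)-3-iodoprop-2-enamide, via acid chloride 24 (not isolated)
Conditions: (COCl)2, DMF (cat.), CH2Cl2, 0 °C → rt, evaporate; then 23, pyridine, CH2Cl2, 0 °C → rt
Reagents that add atoms: none
Why: Acyl chloride formation and N-acylation of the vinylogous-acid amine give the amide, any O-acyl product transferring its acyl group to nitrogen.

Step 15
Reactants: 25 (E)-N-(2-hydroxy-5-oxocyclopent-1-en-1-yl)-3-iodoprop-2-enamide; 26 (E)-1,2-bis(tributylstannyl)ethene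
Product: 27 (2E,4E)-N-(2-hydroxy-5-oxocyclopent-1-en-1-yl)-5-(tributylstannyl)penta-2,4-dienamide
Conditions: 26 (2.5 equiv), PdCl2(MeCN)2 (5 mol%), DMF, rt
Reagents that add atoms: none
Why: Stille coupling with excess distannane stops after one coupling and proceeds with retention of both E geometries.

Step 16
Reactants: 21 (2E,4R)-N-[(3R,4R)-3,4-dihydroxy-3-[(E)-2-iodoethenyl]-6-oxocyclohex-1-en-1-yl]-2,4-dimethyloct-2-enamide; 27 (2E,4E)-N-(2-hydroxy-5-oxocyclopent-1-en-1-yl)-5-(tributylstannyl)penta-2,4-dienamide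
Product: 28 (2E,4R)-N-[(3S,4R)-3,4-dihydroxy-3-[(1E,3E,5E)-7-[(2-hydroxy-5-oxocyclopent-1-en-1-yl)amino]-7-oxohepta-1,3,5-trien-1-yl]-6-oxocyclohex-1-en-1-yl]-2,4-dimethyloct-2-enamide (CNP0154433.2)
Conditions: PdCl2(MeCN)2 (10 mol%), DMF, rt, dark
Reagents that add atoms: none
Why: Stille sp2–sp2 coupling joins the fragments with retention of alkene geometry to give the all-E triene under neutral conditions that tolerate the free diol, the beta-hydroxy ketone and the acidic enol.

## Compound list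

1 | (S)-lactic acid | C[C@H](O)C(=O)O | starting material
2 | pivalaldehyde (2,2-dimethylpropanal) | CC(C)(C)C=O | starting material
3 | (2S,5S)-2-tert-butyl-5-methyl-1,3-dioxolan-4-one | C[C@@H]1O[C@H](C(C)(C)C)OC1=O | intermediate
4 | (2R,5R)-5-bromo-2-tert-butyl-5-methyl-1,3-dioxolan-4-one (Br trans to tert-butyl) | C[C@]1(Br)O[C@H](C(C)(C)C)OC1=O | intermediate
5 | (S)-2-tert-butyl-5-methylidene-1,3-dioxolan-4-one | C=C1O[C@H](C(C)(C)C)OC1=O | intermediate
6 | (E)-1-methoxy-3-(trimethylsilyloxy)buta-1,3-diene | CO/C=C/C(=C)O[Si](C)(C)C | starting material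
7 | (2S,5R,6S)-2-tert-butyl-6-methoxy-8-(trimethylsilyloxy)-1,3-dioxaspiro[4.5]dec-7-en-4-one | CO[C@H]1C=C(O[Si](C)(C)C)CC[C@@]12O[C@H](C(C)(C)C)OC2=O | intermediate
8 | [(1S,2S)-1-hydroxy-2-methoxy-4-(trimethylsilyloxy)cyclohex-3-en-1-yl]methanol | CO[C@H]1C=C(O[Si](C)(C)C)CC[C@]1(O)CO | intermediate
9 | (R)-4-hydroxy-4-(hydroxymethyl)cyclohex-2-en-1-one | O=C1C=C[C@@](O)(CO)CC1 | intermediate
10 | (R)-4-hydroxy-4-(hydroxymethyl)-2-iodocyclohex-2-en-1-one | O=C1C(I)=C[C@@](O)(CO)CC1 | intermediate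
11 | (S)-3-bromo-2-methylpropan-1-ol | BrC[C@@H](C)CO | starting material
12 | (R)-2-methylhexan-1-ol | CCCC[C@@H](C)CO | intermediate
13 | (R)-2-methylhexanal | CCCC[C@@H](C)C=O | intermediate
14 | ethyl (2E,4R)-2,4-dimethyloct-2-enoate | CCCC[C@@H](C)/C=C(\C)C(=O)OCC | intermediate
15 | (2E,4R)-2,4-dimethyloct-2-enamide | CCCC[C@@H](C)/C=C(\C)C(N)=O | intermediate
16 | (2E,4R)-N-[(3R)-3-hydroxy-3-(hydroxymethyl)-6-oxocyclohex-1-en-1-yl]-2,4-dimethyloct-2-enamide | CCCC[C@@H](C)/C=C(\C)C(=O)NC1=C[C@@](O)(CO)CCC1=O | intermediate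
17 | (2E,4R)-N-[(3R)-3-formyl-3-hydroxy-6-oxocyclohex-1-en-1-yl]-2,4-dimethyloct-2-enamide | CCCC[C@@H](C)/C=C(\C)C(=O)NC1=C[C@@](O)(C=O)CCC1=O | intermediate
18 | (2E,4R)-N-[(3R)-3-hydroxy-3-[(E)-2-iodoethenyl]-6-oxocyclohex-1-en-1-yl]-2,4-dimethyloct-2-enamide | CCCC[C@@H](C)/C=C(\C)C(=O)NC1=C[C@@](O)(/C=C/I)CCC1=O | intermediate
19 | (2E,4R)-N-[(3R)-3-hydroxy-3-[(E)-2-iodoethenyl]-6-oxocyclohexa-1,4-dien-1-yl]-2,4-dimethyloct-2-enamide | CCCC[C@@H](C)/C=C(\C)C(=O)NC1=C[C@@](O)(/C=C/I)C=CC1=O | intermediate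
20 | cyclic phenylboronate of 21 (boron bridges the two cis oxygens; cis-fused 2-phenyl-1,3,2-dioxaborolane) | CCCC[C@@H](C)/C=C(\C)C(=O)NC1=C[C@]2(/C=C/I)OB(c3ccccc3)O[C@@H]2CC1=O | intermediate
21 | (2E,4R)-N-[(3R,4R)-3,4-dihydroxy-3-[(E)-2-iodoethenyl]-6-oxocyclohex-1-en-1-yl]-2,4-dimethyloct-2-enamide | CCCC[C@@H](C)/C=C(\C)C(=O)NC1=C[C@@](O)(/C=C/I)[C@H](O)CC1=O | intermediate
22 | (E)-3-iodoprop-2-enoic acid | OC(=O)/C=C/I | starting material
23 | 2-amino-3-hydroxycyclopent-2-en-1-one hydrochloride | NC1=C(O)CCC1=O.Cl | starting material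
24 | (E)-3-iodoprop-2-enoyl chloride | ClC(=O)/C=C/I | intermediate
25 | (E)-N-(2-hydroxy-5-oxocyclopent-1-en-1-yl)-3-iodoprop-2-enamide | I/C=C/C(=O)NC1=C(O)CCC1=O | intermediate
26 | (E)-1,2-bis(tributylstannyl)ethene | CCCC[Sn](CCCC)(CCCC)/C=C/[Sn](CCCC)(CCCC)CCCC | starting material
27 | (2E,4E)-N-(2-hydroxy-5-oxocyclopent-1-en-1-yl)-5-(tributylstannyl)penta-2,4-dienamide | CCCC[Sn](CCCC)(CCCC)/C=C/C=C/C(=O)NC1=C(O)CCC1=O | intermediate
28 | (2E,4R)-N-[(3S,4R)-3,4-dihydroxy-3-[(1E,3E,5E)-7-[(2-hydroxy-5-oxocyclopent-1-en-1-yl)amino]-7-oxohepta-1,3,5-trien-1-yl]-6-oxocyclohex-1-en-1-yl]-2,4-dimethyloct-2-enamide | CCCC[C@@H](C)/C=C(\C)C(=O)NC1=C[C@@](O)(/C=C/C=C/C=C/C(=O)NC2=C(O)CCC2=O)[C@H](O)CC1=O | target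

## Step count and risks

Total steps: 16. Longest linear sequence: 11 (steps 1, 2, 3, 4, 5, 9, 10, 11, 12, 13, 16).

The three steps most likely to fail:

Step 9. The coupling is run on an unprotected gamma-hydroxy iodoenone; carbonate at 60 °C could trigger a vinylogous retro-aldol loss of formaldehyde, and the free diol could sequester copper. The fallback sets out from 9 and comes back at 16. Compound 9 is ketalised (2,2-dimethoxypropane, PPTS, acetone) to the spiro acetonide (5R)-2,2-dimethyl-1,3-dioxaspiro[4.5]dec-6-en-8-one F1. This is iodinated (I2, pyridine) to (5R)-7-iodo-2,2-dimethyl-1,3-dioxaspiro[4.5]dec-6-en-8-one F2. F2 is coupled with 15 (CuI, N,N'-dimethylethylenediamine, Cs2CO3, dioxane, 70 °C) to (2E,4R)-N-[(5R)-2,2-dimethyl-8-oxo-1,3-dioxaspiro[4.5]dec-6-en-7-yl]-2,4-dimethyloct-2-enamide F3. The acetonide is then removed with AcOH–H2O (4:1, 40 °C) to give 16.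

Step 12. Direct IBX dehydrogenation of an amido-enone that also carries a tertiary allylic alcohol may be slow or may divert into oxidative transposition of that alcohol. The fallback sets out from 18 and comes back at 19. Compound 18 is silylated (TMSOTf, Et3N, CH2Cl2, 0 °C) to the cross-conjugated dienol ether (2E,4R)-N-[(3R)-3-[(E)-2-iodoethenyl]-3,6-bis(trimethylsilyloxy)cyclohexa-1,5-dien-1-yl]-2,4-dimethyloct-2-enamide F4. F4 is oxidised with DDQ (2,6-lutidine, CH2Cl2, 0 °C), and aqueous citric acid work-up removes the remaining silyl group to give 19.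

Step 13. The tertiary alcohol may form the boronic hemiester sluggishly, or the adduct may revert by retro-oxa-Michael. The fallback sets out from 19 and comes back at 21. Compound 19 is epoxidised nucleophilically (t-BuOOH, DBU, CH2Cl2, 0 °C) on the face of the small, hydrogen-bonding hydroxyl and at the unsubstituted enone only, to give (2E,4R)-N-[(1S,5R,6R)-5-hydroxy-5-[(E)-2-iodoethenyl]-2-oxo-7-oxabicyclo[4.1.0]hept-3-en-3-yl]-2,4-dimethyloct-2-enamide F5 (oxirane cis to the hydroxyl). The epoxy ketone is then opened reductively at the alpha C–O bond (PhSeSePh, NaBH4, AcOH, EtOH, 0 °C) to give the beta-hydroxy ketone 21.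

## Further compounds

F1 | step 9 | (5R)-2,2-dimethyl-1,3-dioxaspiro[4.5]dec-6-en-8-one | O=C1C=C[C@]2(CC1)COC(C)(C)O2
F2 | step 9 | (5R)-7-iodo-2,2-dimethyl-1,3-dioxaspiro[4.5]dec-6-en-8-one | O=C1C(I)=C[C@]2(CC1)COC(C)(C)O2
F3 | step 9 | (2E,4R)-N-[(5R)-2,2-dimethyl-8-oxo-1,3-dioxaspiro[4.5]dec-6-en-7-yl]-2,4-dimethyloct-2-enamide | CCCC[C@@H](C)/C=C(\C)C(=O)NC1=C[C@]2(CCC1=O)COC(C)(C)O2
F4 | step 12 | (2E,4R)-N-[(3R)-3-[(E)-2-iodoethenyl]-3,6-bis(trimethylsilyloxy)cyclohexa-1,5-dien-1-yl]-2,4-dimethyloct-2-enamide | CCCC[C@@H](C)/C=C(\C)C(=O)NC1=C[C@@](O[Si](C)(C)C)(/C=C/I)CC=C1O[Si](C)(C)C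
F5 | step 13 | (2E,4R)-N-[(1S,5R,6R)-5-hydroxy-5-[(E)-2-iodoethenyl]-2-oxo-7-oxabicyclo[4.1.0]hept-3-en-3-yl]-2,4-dimethyloct-2-enamide | CCCC[C@@H](C)/C=C(\C)C(=O)NC1=C[C@@](O)(/C=C/I)[C@@H]2O[C@@H]2C1=O
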